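The route rests on disconnecting the bond between C2 of the pyranone ring and C1′ of the prenylated B ring. C2 is the β-carbon of the C4 carbonyl, so the flat, achiral 5,7-disilylated chromone is the electrophile and the 4-silyloxy-3,5-diprenylphenyl unit, as an arylzinc, the nucleophile. A Rh(I)/(S)-BINAP-catalysed 1,4-addition with chlorosilane trapping joins both halves, sets C2 by catalyst control and releases the C3=C4 silyl enol ether. That enol ether is the handle for installing the C3 hydroxyl trans to the aryl group by Rubottom oxidation; one fluoride treatment then unveils all hydroxyls.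

Key step: step 4

Remark: the target is read as the (2R,3R)-configured, 2,3-trans dihydroflavonol, and 5,7-dihydroxychromone (6) is taken as a purchasable starting material.

Step 1
Reactants: 1 4-bromophenol; 2 prenyl bromide (1-bromo-3-methylbut-2-ene)
Product: 4 4-bromo-2,6-bis(3-methylbut-2-en-1-yl)phenol, via monoprenyl phenol 3 (not isolated)
Conditions: NaH (2.2 equiv), 2 (2.2 equiv), toluene, 0 °C → rt
Reagents that add atoms: none
Why: Ortho-selective C-alkylation of a sodium phenoxide in a non-polar solvent (phenoxide C-prenylation): the aggregated ion pair alkylates at the ring carbons next to oxygen with the primary carbon of the allyl bromide, the para position is blocked by bromine, and rearomatisation after each alkylation should give the 2,6-diprenyl phenol.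

Step 2
Reactants: 4 4-bromo-2,6-bis(3-methylbut-2-en-1-yl)phenol
Product: 5 [4-bromo-2,6-bis(3-methylbut-2-en-1-yl)phenoxy](tert-butyl)dimethylsilane
Conditions: TBSCl, imidazole, DMF, 40 °C
Reagents that add atoms: tert-butyldimethylsilyl chloride, CC(C)(C)[Si](C)(C)Cl
Why: Imidazole-promoted silylation of a phenol, needed so that the acidic OH does not quench the aryllithium of step 4; the two ortho CH2 groups slow but should not prevent the reaction.

Step 3
Reactants: 6 5,7-dihydroxy-4H-chromen-4-one
Product: 7 5,7-bis[(tert-butyldimethylsilyl)oxy]-4H-chromen-4-one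
Conditions: TBSOTf (2.5 equiv), 2,6-lutidine, CH2Cl2, 0 °C → rt
Reagents that add atoms: tert-butyldimethylsilyl trifluoromethanesulfonate, CC(C)(C)[Si](C)(C)OS(=O)(=O)C(F)(F)F
Why: Silylation with a silyl triflate, electrophilic enough to cap the hydrogen-bonded 5-OH as well as the acidic 7-OH, so that the enone stays aprotic for the organozinc step.

Step 4
Reactants: 5 [4-bromo-2,6-bis(3-methylbut-2-en-1-yl)phenoxy](tert-butyl)dimethylsilane; 7 5,7-bis[(tert-butyldimethylsilyl)oxy]-4H-chromen-4-one
Product: 10 (2S)-5,7-bis[(tert-butyldimethylsilyl)oxy]-2-{4-[(tert-butyldimethylsilyl)oxy]-3,5-bis(3-methylbut-2-en-1-yl)phenyl}-4-[(trimethylsilyl)oxy]-2H-chromene, via aryllithium 8 (not isolated), via arylzinc chloride 9 (not isolated)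
Conditions: 5 (1.5 equiv), t-BuLi (2 equiv per 5), THF, −78 °C; ZnCl2, −78 °C → rt; then 7, [RhCl((S)-BINAP)]2 (cat.), Me3SiCl (1.5 equiv), THF, 20 °C; non-aqueous work-up (pentane, filtration through basic alumina), used at once
Reagents that add atoms: chlorotrimethylsilane, C[Si](C)(C)Cl
Why: Rhodium-catalysed asymmetric 1,4-addition (conjugate arylation): the aryl group passes from zinc to the (S)-BINAP–Rh(I) centre, the aryl–Rh species inserts the C2=C3 bond of 7 with the aryl going to C2, and Me3SiCl silylates the resulting oxa-π-allyl rhodium (or zinc) enolate at O4, which returns Rh–Cl and releases 10. The closest known reaction type is the Rh/BINAP-catalysed addition of arylzinc chlorides with chlorosilane to 4-quinolones and 2,3-dihydro-4-pyridones, and chromones are established acceptors in Rh-catalysed asymmetric 1,4-arylation with arylboron reagents. No ring is closed. The C2 stereocentre is set by catalyst control, the C2-symmetric diphosphine shielding one enantiotopic face of the planar enone; (S)-BINAP is expected to give the 2S product by analogy with its sense on cyclic enones, and the antipodal ligand is used should the first run show the opposite sense. The step needs enantiofacial selectivity, 1,4- over 1,2-addition and chemoselectivity for C2=C3 over the two prenyl alkenes, which the soft aryl–Rh(I) nucleophile and the unhindered, carbonyl-activated C2=C3 bond should secure. Because the enolate is silylated as it forms, no free enolate is left to expel the ring phenoxide, so the retro-oxa-Michael opening that would erase C2 should be avoided.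

Step 5
Reactants: 10 (2S)-5,7-bis[(tert-butyldimethylsilyl)oxy]-2-{4-[(tert-butyldimethylsilyl)oxy]-3,5-bis(3-methylbut-2-en-1-yl)phenyl}-4-[(trimethylsilyl)oxy]-2H-chromene
Product: 12 Cathayanon H [(2R,3R)-3,5,7-trihydroxy-2-[4-hydroxy-3,5-bis(3-methylbut-2-en-1-yl)phenyl]-2,3-dihydro-4H-chromen-4-one], via siloxy epoxide 11 (not isolated)
Conditions: DMDO (1.05 equiv), acetone/CH2Cl2, −78 → −40 °C; volatiles removed cold; then TBAF/AcOH (1:1), THF, 0 °C → rt
Reagents that add atoms: dimethyldioxirane, CC1(C)OO1
Why: Rubottom oxidation: the dioxirane should epoxidise the electron-rich C3=C4 silyl enol ether far faster than the isolated trisubstituted prenyl alkenes and from the face anti to the C2 aryl group (substrate control, as in oxidations of flav-3-enes), which sets C3 as 3R (2,3-trans, also the thermodynamically preferred diequatorial ketol), and acetic acid-buffered fluoride then collapses the siloxy epoxide to the α-hydroxy ketone and cleaves the three aryl silyl ethers without exposing the base-sensitive dihydroflavonol to free alkoxide.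

Compound list
1 | 4-bromophenol | Oc1ccc(Br)cc1 | starting material
2 | prenyl bromide (1-bromo-3-methylbut-2-ene) | CC(C)=CCBr | starting material
3 | 4-bromo-2-(3-methylbut-2-en-1-yl)phenol (monoprenyl phenol, not isolated in step 1) | CC(C)=CCc1cc(Br)ccc1O | intermediate
4 | 4-bromo-2,6-bis(3-methylbut-2-en-1-yl)phenol | CC(C)=CCc1cc(Br)cc(CC=C(C)C)c1O | intermediate
5 | [4-bromo-2,6-bis(3-methylbut-2-en-1-yl)phenoxy](tert-butyl)dimethylsilane | CC(C)=CCc1cc(Br)cc(CC=C(C)C)c1O[Si](C)(C)C(C)(C)C | intermediate
6 | 5,7-dihydroxy-4H-chromen-4-one (5,7-dihydroxychromone) | O=c1ccoc2cc(O)cc(O)c12 | starting material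
7 | 5,7-bis[(tert-butyldimethylsilyl)oxy]-4H-chromen-4-one | O=c1ccoc2cc(O[Si](C)(C)C(C)(C)C)cc(O[Si](C)(C)C(C)(C)C)c12 | intermediate
8 | {4-[(tert-butyldimethylsilyl)oxy]-3,5-bis(3-methylbut-2-en-1-yl)phenyl}lithium (aryllithium, not isolated) | [Li]c1cc(CC=C(C)C)c(O[Si](C)(C)C(C)(C)C)c(CC=C(C)C)c1 | intermediate
9 | chloro{4-[(tert-butyldimethylsilyl)oxy]-3,5-bis(3-methylbut-2-en-1-yl)phenyl}zinc (arylzinc chloride, not isolated) | Cl[Zn]c1cc(CC=C(C)C)c(O[Si](C)(C)C(C)(C)C)c(CC=C(C)C)c1 | intermediate
10 | (2S)-5,7-bis[(tert-butyldimethylsilyl)oxy]-2-{4-[(tert-butyldimethylsilyl)oxy]-3,5-bis(3-methylbut-2-en-1-yl)phenyl}-4-[(trimethylsilyl)oxy]-2H-chromene | CC(C)=CCc1cc([C@H]2Oc3cc(O[Si](C)(C)C(C)(C)C)cc(O[Si](C)(C)C(C)(C)C)c3C(O[Si](C)(C)C)=C2)cc(CC=C(C)C)c1O[Si](C)(C)C(C)(C)C | intermediate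
11 | (2R,3R,4R)-3,4-epoxide of 10 (flavan numbering), oxirane oxygen on the face opposite to the C2 aryl group, C4 bearing the trimethylsilyloxy group (siloxy epoxide, not isolated) | CC(C)=CCc1cc([C@H]2Oc3cc(O[Si](C)(C)C(C)(C)C)cc(O[Si](C)(C)C(C)(C)C)c3[C@@]4(O[Si](C)(C)C)[C@@H]2O4)cc(CC=C(C)C)c1O[Si](C)(C)C(C)(C)C | intermediate
12 | Cathayanon H, (2R,3R)-3,5,7-trihydroxy-2-[4-hydroxy-3,5-bis(3-methylbut-2-en-1-yl)phenyl]-2,3-dihydro-4H-chromen-4-one | CC(C)=CCc1cc([C@H]2Oc3cc(O)cc(O)c3C(=O)[C@@H]2O)cc(CC=C(C)C)c1O | target

Total step count: 5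
Longest linear sequence: 4 steps (steps 1, 2, 4, 5)

Steps most likely to fail

Step 4. The processes at risk are: proton transfer from the doubly activated ArCH2–CH=C positions to the aryllithium before transmetalation; slow insertion into the electron-rich 5,7-dioxygenated chromone; or incomplete silyl trapping, which would let the enolate open the pyranone ring and erode the C2 configuration. The fallback sets out from 5 and 7 and comes back to the route at 10. Bromine–lithium exchange on 5 with n-BuLi in the presence of triisopropyl borate (in situ quench, THF, −78 °C) and mild acidic work-up would give {4-[(tert-butyldimethylsilyl)oxy]-3,5-bis(3-methylbut-2-en-1-yl)phenyl}boronic acid F1. Its Pd(II)-catalysed asymmetric conjugate addition to 7 (Pd(OCOCF3)2, t-BuPyOx, NH4PF6, H2O, ClCH2CH2Cl, 60 °C; the (R)-ligand is expected to give the 2S series) is a base-free, protic process of a type established for chromones and would give the (2S)-flavanone F2. Soft enolisation (Me3SiOTf, Et3N, CH2Cl2, 0 °C) would then return to 10.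

Step 5. The processes at risk are competing epoxidation of the prenyl double bonds by the dioxirane, oxygen delivery syn to the aryl group, and ring opening at C2 during desilylation. The fallback sets out from 10 and comes back at 12. MeLi (THF, −30 °C) would cleave the O–SiMe3 bond to give the lithium enolate F3. At −78 °C this would be hydroxylated by (camphorsulfonyl)oxaziridine, an oxidant that leaves isolated alkenes untouched, anti to the aryl group; acetic acid quench would give the tris-silylated (2R,3R)-dihydroflavonol F4. TBAF/AcOH in THF would then give 12.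

Step 1. The processes at risk are O-alkylation, SN2′ attack and mono- or over-alkylation competing with the twofold ortho C-alkylation. The fallback sets out from 1 and comes back at 4. Pd(0)-catalysed O-allylation of 1 with methyl 2-methylbut-3-en-2-yl carbonate (Pd(PPh3)4, THF, 0 °C) would give the 1,1-dimethylallyl aryl ether F5. Aromatic Claisen rearrangement (PhNEt2, 150–180 °C), with the para position blocked, would give the ortho-prenyl phenol 3. The same O-allylation of 3 would give the ether F6, and a second Claisen rearrangement into the remaining ortho position would give 4.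

Further compounds
F1 | step 4 | {4-[(tert-butyldimethylsilyl)oxy]-3,5-bis(3-methylbut-2-en-1-yl)phenyl}boronic acid | CC(C)=CCc1cc(B(O)O)cc(CC=C(C)C)c1O[Si](C)(C)C(C)(C)C
F2 | step 4 | (2S)-5,7-bis[(tert-butyldimethylsilyl)oxy]-2-{4-[(tert-butyldimethylsilyl)oxy]-3,5-bis(3-methylbut-2-en-1-yl)phenyl}-2,3-dihydro-4H-chromen-4-one | CC(C)=CCc1cc([C@H]2Oc3cc(O[Si](C)(C)C(C)(C)C)cc(O[Si](C)(C)C(C)(C)C)c3C(=O)C2)cc(CC=C(C)C)c1O[Si](C)(C)C(C)(C)C
F3 | step 5 | lithium (2S)-5,7-bis[(tert-butyldimethylsilyl)oxy]-2-{4-[(tert-butyldimethylsilyl)oxy]-3,5-bis(3-methylbut-2-en-1-yl)phenyl}-2H-chromen-4-olate | CC(C)=CCc1cc([C@H]2Oc3cc(O[Si](C)(C)C(C)(C)C)cc(O[Si](C)(C)C(C)(C)C)c3C(O[Li])=C2)cc(CC=C(C)C)c1O[Si](C)(C)C(C)(C)C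
F4 | step 5 | (2R,3R)-5,7-bis[(tert-butyldimethylsilyl)oxy]-2-{4-[(tert-butyldimethylsilyl)oxy]-3,5-bis(3-methylbut-2-en-1-yl)phenyl}-3-hydroxy-2,3-dihydro-4H-chromen-4-one | CC(C)=CCc1cc([C@H]2Oc3cc(O[Si](C)(C)C(C)(C)C)cc(O[Si](C)(C)C(C)(C)C)c3C(=O)[C@@H]2O)cc(CC=C(C)C)c1O[Si](C)(C)C(C)(C)C
F5 | step 1 | 1-bromo-4-[(2-methylbut-3-en-2-yl)oxy]benzene | C=CC(C)(C)Oc1ccc(Br)cc1
F6 | step 1 | 4-bromo-1-[(2-methylbut-3-en-2-yl)oxy]-2-(3-methylbut-2-en-1-yl)benzene | C=CC(C)(C)Oc1ccc(Br)cc1CC=C(C)C
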